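**Plan**

1. Numbering: the tricyclic half is numbered as an indane (C1 carries the CH2 link, C3a the lactone carbonyl, C4 Br, C7 Me and the lactone O, C7a H); ring A is C1′ (carbinol), C3′ (CMe2), C4′ (CHBr).
2. Ring A is cut twice in one retro-step: the exocyclic C1′–CH2 bond and the ring bond C2′–C3′. The enabling feature is that C4′ flanks the CMe2 carbon C3′ and lies 1,4 to the carbinol C1′, which is the pattern left by chair cyclization of a 2,2-dimethyloxirane (C3′/C4′) onto a C1′=C2′ alkene. With boron on C1′, the CH2 of the tricycle arrives by a boron-to-carbon shift as the ring closes.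
3. Tricycle: the lactone O–C7 bond is cut back to a C6=C7 alkene acid, then the cyclohexene is cut by retro-Diels–Alder (C3a–C7a and C4–C5) to an acyclic triene carrying a (Z)-β-bromo enal.
4. Forward order: chain assembly, then cyclopentane and cyclohexene together (intramolecular Diels–Alder), then the lactone, then ring A and the fragment union in one step, then C4′–OH to C4′–Br, and last C–B to C–OH.
5. Stereochemistry: C1 from a Cu-catalysed enantioselective allylic substitution; C7a, C3a and C4 relayed from C1 and the Z-bromoalkene in the Diels–Alder step; C7 from the bridging lactone; C1′ from a Shi epoxide through the chair cascade; C4′–Br by ketone, axial alcohol, invertive bromination.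

Key step: step 16

Remark: Bpin stands for 4,4,5,5-tetramethyl-1,3,2-dioxaborolan-2-yl. It is assumed that the L-fructose-derived (ent-Shi) ketone is the catalyst enantiomer that gives the (3S)-epoxide and that the NHC–Cu enantiomer in step 9 is chosen to give the (5R)-boronate.

Step 1
Reactants: 1 5-bromo-2-methylpent-2-ene
Product: 2 6-methylhept-5-en-1-yne
Conditions: lithium acetylide–ethylenediamine, DMSO, 10 °C → rt
Reagents that add atoms: lithium acetylide–ethylenediamine complex, [Li+].[C-]#C.NCCN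
Why: SN2 alkylation of the acetylide by the primary bromide should give the enyne; no stereocentre is formed.

Step 2
Reactants: 2 6-methylhept-5-en-1-yne
Product: 4 2-bromo-6-methylhepta-1,5-diene, via alkenylborane 3 (not isolated)
Conditions: B-bromo-9-BBN, CH2Cl2, 0 °C; then AcOH
Reagents that add atoms: B-bromo-9-borabicyclo[3.3.1]nonane, BrB1C2CCCC1CCC2
Why: syn-bromoboration of the terminal alkyne puts bromine on the internal carbon and protodeboronation with acetic acid should give the 2-bromo-1-alkene, the trisubstituted alkene being inert to haloboration.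

Step 3
Reactants: 4 2-bromo-6-methylhepta-1,5-diene
Product: 5 (3S)-3-(3-bromobut-3-en-1-yl)-2,2-dimethyloxirane
Conditions: ent-Shi ketone (30 mol %), Oxone, K2CO3, Bu4NHSO4, MeCN/DMM/buffer pH 10.5, 0 °C
Reagents that add atoms: potassium peroxymonosulfate (Oxone), [K+].[O-]S(=O)(=O)OO
Why: Shi asymmetric epoxidation should oxidize only the electron-rich trisubstituted alkene (the bromoalkene is electron-poor), the chiral dioxirane setting the (3S) centre that becomes C4′.

Step 4
Reactants: 6 prop-2-yn-1-ol; 7 but-3-en-1-ylmagnesium bromide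
Product: 9 (2Z)-2-(bromomethylidene)hex-5-en-1-ol, via alkenylmagnesium 8 (not isolated)
Conditions: 7 (3 equiv), CuI (10 mol %), Et2O/THF, −10 °C → rt; then NBS, −40 → 0 °C
Reagents that add atoms: N-bromosuccinimide, BrN1C(=O)CCC1=O
Why: copper-catalysed anti-carbomagnesiation of the propargylic alkoxide delivers the alkyl group to the internal carbon and magnesium to the terminal carbon cis to CH2O (chelate), and bromination of the alkenyl Grignard with retention should give the Z-bromoalkene (Br cis to CH2OH).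

Step 5
Reactants: 9 (2Z)-2-(bromomethylidene)hex-5-en-1-ol
Product: 10 {[(2Z)-2-(bromomethylidene)hex-5-en-1-yl]oxy}(tert-butyl)dimethylsilane
Conditions: TBSCl, imidazole, CH2Cl2, rt
Reagents that add atoms: tert-butyldimethylsilyl chloride, CC(C)(C)[Si](C)(C)Cl
Why: standard silylation of the primary allylic alcohol protects it through the base, hydride and ylide steps that follow.

Step 6
Reactants: 10 {[(2Z)-2-(bromomethylidene)hex-5-en-1-yl]oxy}(tert-butyl)dimethylsilane
Product: 11 methyl (2E,6Z)-7-bromo-6-{[(tert-butyldimethylsilyl)oxy]methyl}hepta-2,6-dienoate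
Conditions: methyl acrylate (4 equiv), Hoveyda–Grubbs II (3 mol %), CH2Cl2, 40 °C
Reagents that add atoms: methyl acrylate, C=CC(=O)OC
Why: olefin cross-metathesis of the terminal alkene with an acrylate should give the E-enoate, the trisubstituted bromoalkene being unreactive toward the ruthenium carbene.

Step 7
Reactants: 11 methyl (2E,6Z)-7-bromo-6-{[(tert-butyldimethylsilyl)oxy]methyl}hepta-2,6-dienoate
Product: 12 (2E,6Z)-7-bromo-6-{[(tert-butyldimethylsilyl)oxy]methyl}hepta-2,6-dien-1-ol
Conditions: DIBAL-H (2.2 equiv), CH2Cl2, −78 °C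
Reagents that add atoms: none
Why: 1,2-reduction of the enoate by DIBAL-H should give the E-allylic alcohol without touching the vinyl bromide or the silyl ether.

Step 8
Reactants: 12 (2E,6Z)-7-bromo-6-{[(tert-butyldimethylsilyl)oxy]methyl}hepta-2,6-dien-1-ol
Product: 13 (2E,6Z)-7-bromo-6-{[(tert-butyldimethylsilyl)oxy]methyl}hepta-2,6-dien-1-yl diethyl phosphate
Conditions: ClP(O)(OEt)2, pyridine, DMAP (cat.), CH2Cl2, 0 °C
Reagents that add atoms: diethyl chlorophosphate, CCOP(=O)(Cl)OCC
Why: phosphorylation of the primary allylic alcohol gives the leaving group needed for copper-catalysed allylic substitution.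

Step 9
Reactants: 13 (2E,6Z)-7-bromo-6-{[(tert-butyldimethylsilyl)oxy]methyl}hepta-2,6-dien-1-yl diethyl phosphate
Product: 14 {[(2Z,5R)-2-(bromomethylidene)-5-[(Bpin)methyl]hept-6-en-1-yl]oxy}(tert-butyl)dimethylsilane
Conditions: CH2(Bpin)2, NaOMe, chiral sulfonate-bearing NHC–CuCl (5 mol %), THF, 22 °C
Reagents that add atoms: bis[(pinacolato)boryl]methane, CC1(C)OB(CB2OC(C)(C)C(C)(C)O2)OC1(C)C
Why: copper-catalysed enantioselective allylic substitution (SN2′) with diborylmethane, in which methoxide-induced deborylation gives a Cu–CH2Bpin nucleophile, should form the C1 stereocentre (5R here) under catalyst control and install the CH2Bpin handle for the key step.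

Step 10
Reactants: 14 {[(2Z,5R)-2-(bromomethylidene)-5-[(Bpin)methyl]hept-6-en-1-yl]oxy}(tert-butyl)dimethylsilane
Product: 15 (2E,4R,7Z)-8-bromo-7-{[(tert-butyldimethylsilyl)oxy]methyl}-2-methyl-4-[(Bpin)methyl]octa-2,7-dienal
Conditions: methacrolein (10 equiv), Hoveyda–Grubbs II (5–10 mol %), 1,4-benzoquinone (10 mol %), CH2Cl2, 40 °C
Reagents that add atoms: methacrolein, CC(=C)C=O
Why: cross-metathesis of the vinyl group with methacrolein should give the thermodynamically preferred E-2-methyl enal, benzoquinone suppressing alkene migration that would erase the allylic stereocentre.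

Step 11
Reactants: 15 (2E,4R,7Z)-8-bromo-7-{[(tert-butyldimethylsilyl)oxy]methyl}-2-methyl-4-[(Bpin)methyl]octa-2,7-dienal
Product: 16 tert-butyl{[(2Z,5R,6E)-2-(bromomethylidene)-7-methyl-5-[(Bpin)methyl]nona-6,8-dien-1-yl]oxy}dimethylsilane
Conditions: Ph3PCH3Br, KHMDS, THF, −78 → 0 °C (aldehyde added to the ylide at −78 °C)
Reagents that add atoms: methyltriphenylphosphonium bromide, [Br-].C[P+](c1ccccc1)(c1ccccc1)c1ccccc1
Why: Wittig methylenation of the enal should give the E-configured 2-methyl-1,3-diene, fast carbonyl addition at low temperature avoiding γ-deprotonation at the stereocentre.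

Step 12
Reactants: 16 tert-butyl{[(2Z,5R,6E)-2-(bromomethylidene)-7-methyl-5-[(Bpin)methyl]nona-6,8-dien-1-yl]oxy}dimethylsilane
Product: 17 (2Z,5R,6E)-2-(bromomethylidene)-7-methyl-5-[(Bpin)methyl]nona-6,8-dien-1-ol
Conditions: CSA (10 mol %), MeOH/CH2Cl2, 0 °C
Reagents that add atoms: none
Why: acid-catalysed methanolysis should remove the primary TBS ether while the alkyl pinacol boronate and the diene are left intact.

Step 13
Reactants: 17 (2Z,5R,6E)-2-(bromomethylidene)-7-methyl-5-[(Bpin)methyl]nona-6,8-dien-1-ol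
Product: 19 (1R,3aS,4S,7aR)-4-bromo-7-methyl-1-[(Bpin)methyl]-2,3,3a,4,5,7a-hexahydro-1H-indene-3a-carbaldehyde, via trienal 18 (not isolated)
Conditions: Dess–Martin periodinane, CH2Cl2, 0 °C → rt; filtered; then PhMe, BHT, 90 °C
Reagents that add atoms: none
Why: Dess–Martin oxidation gives the (Z)-β-bromo enal, whose type-1 intramolecular Diels–Alder reaction should pass through the aldehyde-endo, tether-anti transition state (trans ring fusion, reinforced by the C7 methyl next to the tethered diene terminus), the Z geometry giving Br cis to CHO and A(1,3) strain between the diene methyl and the allylic stereocentre placing the CH2Bpin arm anti to the incoming dienophile (cis to H-7a).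

Step 14
Reactants: 19 (1R,3aS,4S,7aR)-4-bromo-7-methyl-1-[(Bpin)methyl]-2,3,3a,4,5,7a-hexahydro-1H-indene-3a-carbaldehyde
Product: 20 (1R,3aS,4S,7aR)-4-bromo-7-methyl-1-[(Bpin)methyl]-2,3,3a,4,5,7a-hexahydro-1H-indene-3a-carboxylic acid
Conditions: NaClO2, NaH2PO4, 2-methylbut-2-ene, t-BuOH/H2O, 0 °C → rt
Reagents that add atoms: sodium chlorite, [Na+].[O-]Cl=O
Why: Pinnick oxidation should convert the non-enolizable neopentyl aldehyde into the acid, the scavenger protecting the ring alkene from hypochlorous acid.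

Step 15
Reactants: 20 (1R,3aS,4S,7aR)-4-bromo-7-methyl-1-[(Bpin)methyl]-2,3,3a,4,5,7a-hexahydro-1H-indene-3a-carboxylic acid
Product: 21 (1R,3aS,4S,7R,7aS)-4-bromo-7-hydroxy-7-methyl-1-[(Bpin)methyl]octahydro-1H-indene-3a-carboxylic acid γ-lactone
Conditions: TfOH (10 mol %), CH2Cl2, 0 °C
Reagents that add atoms: none
Why: acid-catalysed Markovnikov lactonization of the γ,δ-unsaturated acid (protonation at C6, capture of the tertiary C7 cation by the axial angular carboxyl group) should close the bridging γ-lactone, the 1,3-diaxial bridge fixing the C7 configuration.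

Step 16
Reactants: 5 (3S)-3-(3-bromobut-3-en-1-yl)-2,2-dimethyloxirane; 21 (1R,3aS,4S,7R,7aS)-4-bromo-7-hydroxy-7-methyl-1-[(Bpin)methyl]octahydro-1H-indene-3a-carboxylic acid γ-lactone
Product: 24 (1S,3aS,4S,7R,7aS)-4-bromo-7-hydroxy-1-{[(1R,4S)-4-hydroxy-3,3-dimethyl-1-(Bpin)cyclohexyl]methyl}-7-methyloctahydro-1H-indene-3a-carboxylic acid γ-lactone, via vinyllithium 22 (not isolated), via boronate complex 23 (not isolated)
Conditions: 5 (1.05 equiv), t-BuLi (2.1 equiv), Et2O, −78 °C; 21, THF, −78 °C; Zn(OTf)2 (1.2 equiv), CH2Cl2, −78 → 0 °C; H2O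
Reagents that add atoms: none
Why: Proposed new method: the vinyllithium adds to the boronic ester to give an alkenyl boronate complex, whose borate-activated CH2= terminus should attack the Lewis-acid-activated epoxide at its tertiary carbon while the positive charge developing on the boron-bearing carbon triggers an antiperiplanar 1,2-shift of the primary alkyl group (the CH2 of the tricycle) from boron to carbon, so that the C1′–CH2 bond and ring A form in one event. The closest known reaction types are the electrophile-induced 1,2-metalate rearrangement of alkenyl boronate complexes (Zweifel type; lithium alkenyltrialkylborates are known to react in this way with oxiranes) and the Lewis-acid epoxide-initiated cation–olefin cyclization. Ring A closes in the 6-endo mode (endo opening of the epoxide at C3′, both alkene carbons in the ring) through a chair transition state. C4′ keeps the epoxide configuration with its C–O bond equatorial, and C1′ is set by that chair together with the anti addition across the alkene, so the migrating CH2 ends equatorial and boron axial, cis to the C4′ oxygen. The step needs the vinyllithium to add to boron and not to the lactone (boronic ester far more electrophilic at −78 °C, lactone carbonyl neopentyl) and the epoxide to open at the tertiary carbon without loss of the pinacol ligand (2,2-dimethyl substitution; a zinc Lewis acid of the kind that coexists with boronate complexes).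

Step 17
Reactants: 24 (1S,3aS,4S,7R,7aS)-4-bromo-7-hydroxy-1-{[(1R,4S)-4-hydroxy-3,3-dimethyl-1-(Bpin)cyclohexyl]methyl}-7-methyloctahydro-1H-indene-3a-carboxylic acid γ-lactone
Product: 25 (1S,3aS,4S,7R,7aS)-4-bromo-1-{[(1R)-3,3-dimethyl-4-oxo-1-(Bpin)cyclohexyl]methyl}-7-hydroxy-7-methyloctahydro-1H-indene-3a-carboxylic acid γ-lactone
Conditions: Dess–Martin periodinane, CH2Cl2, rt
Reagents that add atoms: none
Why: Dess–Martin oxidation of the only free alcohol gives the C4′ ketone, keeping the tertiary carbinol masked as the C–B bond and erasing the equatorial C4′ configuration so that it can be reset.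

Step 18
Reactants: 25 (1S,3aS,4S,7R,7aS)-4-bromo-1-{[(1R)-3,3-dimethyl-4-oxo-1-(Bpin)cyclohexyl]methyl}-7-hydroxy-7-methyloctahydro-1H-indene-3a-carboxylic acid γ-lactone
Product: 26 (1S,3aS,4S,7R,7aS)-4-bromo-7-hydroxy-1-{[(1R,4R)-4-hydroxy-3,3-dimethyl-1-(Bpin)cyclohexyl]methyl}-7-methyloctahydro-1H-indene-3a-carboxylic acid γ-lactone
Conditions: L-Selectride, THF, −78 °C; non-oxidative work-up
Reagents that add atoms: none
Why: in the chair with the CH2 arm equatorial, the bulky trialkylborohydride should attack the ketone next to the gem-dimethyl carbon from the equatorial side (as with 4,4-dimethyl-3-keto rings), giving the axial C4′ alcohol trans to boron, and at −78 °C the hindered lactone is not reduced.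

Step 19
Reactants: 26 (1S,3aS,4S,7R,7aS)-4-bromo-7-hydroxy-1-{[(1R,4R)-4-hydroxy-3,3-dimethyl-1-(Bpin)cyclohexyl]methyl}-7-methyloctahydro-1H-indene-3a-carboxylic acid γ-lactone
Product: 27 (1S,3aS,4S,7R,7aS)-4-bromo-1-{[(1R,4S)-4-bromo-3,3-dimethyl-1-(Bpin)cyclohexyl]methyl}-7-hydroxy-7-methyloctahydro-1H-indene-3a-carboxylic acid γ-lactone
Conditions: CBr4, P(n-Oct)3, toluene, 0 → 60 °C
Reagents that add atoms: carbon tetrabromide, BrC(Br)(Br)Br
Why: Appel-type deoxybromination with a trialkylphosphine should displace the axial alkoxyphosphonium group by bromide with inversion (SN2) to give the equatorial C4′ bromide cis to boron, the carbinol still being masked as C–B so that it can neither ionize nor close a 1,4-ether bridge.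

Step 20
Reactants: 27 (1S,3aS,4S,7R,7aS)-4-bromo-1-{[(1R,4S)-4-bromo-3,3-dimethyl-1-(Bpin)cyclohexyl]methyl}-7-hydroxy-7-methyloctahydro-1H-indene-3a-carboxylic acid γ-lactone
Product: 28 (1S,3aS,4S,7R,7aS)-4-bromo-1-{[(1S,4S)-4-bromo-1-hydroxy-3,3-dimethylcyclohexyl]methyl}-7-hydroxy-7-methyloctahydro-1H-indene-3a-carboxylic acid γ-lactone (the target)
Conditions: H2O2 (30 %), NaOH (aq), THF, 0 °C → rt; then pH 3–4
Reagents that add atoms: hydrogen peroxide, OO
Why: oxidation of the tertiary boronic ester (boron-to-oxygen 1,2-shift) proceeds with retention and should give the axial tertiary alcohol cis to the C4′ bromide, the equatorial neopentyl bromides resisting E2 and any opened lactone reclosing on acidification.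

**Compound list**

1 | 5-bromo-2-methylpent-2-ene | CC(C)=CCCBr | starting material
2 | 6-methylhept-5-en-1-yne | C#CCCC=C(C)C | intermediate
3 | 9-[(1Z)-2-bromo-6-methylhepta-1,5-dien-1-yl]-9-borabicyclo[3.3.1]nonane | CC(C)=CCC/C(Br)=C/B1C2CCCC1CCC2 | intermediate
4 | 2-bromo-6-methylhepta-1,5-diene | C=C(Br)CCC=C(C)C | intermediate
5 | (3S)-3-(3-bromobut-3-en-1-yl)-2,2-dimethyloxirane | C=C(Br)CC[C@@H]1OC1(C)C | intermediate
6 | prop-2-yn-1-ol | C#CCO | starting material
7 | but-3-en-1-ylmagnesium bromide | C=CCC[Mg]Br | starting material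
8 | bromomagnesium (2Z)-2-[(bromomagnesio)methylidene]hex-5-en-1-olate | C=CCC/C(CO[Mg]Br)=C/[Mg]Br | intermediate
9 | (2Z)-2-(bromomethylidene)hex-5-en-1-ol | C=CCC/C(CO)=C/Br | intermediate
10 | {[(2Z)-2-(bromomethylidene)hex-5-en-1-yl]oxy}(tert-butyl)dimethylsilane | C=CCC/C(CO[Si](C)(C)C(C)(C)C)=C/Br | intermediate
11 | methyl (2E,6Z)-7-bromo-6-{[(tert-butyldimethylsilyl)oxy]methyl}hepta-2,6-dienoate | COC(=O)/C=C/CC/C(CO[Si](C)(C)C(C)(C)C)=C/Br | intermediate
12 | (2E,6Z)-7-bromo-6-{[(tert-butyldimethylsilyl)oxy]methyl}hepta-2,6-dien-1-ol | OC/C=C/CC/C(CO[Si](C)(C)C(C)(C)C)=C/Br | intermediate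
13 | (2E,6Z)-7-bromo-6-{[(tert-butyldimethylsilyl)oxy]methyl}hepta-2,6-dien-1-yl diethyl phosphate | CCOP(=O)(OCC)OC/C=C/CC/C(CO[Si](C)(C)C(C)(C)C)=C/Br | intermediate
14 | {[(2Z,5R)-2-(bromomethylidene)-5-[(Bpin)methyl]hept-6-en-1-yl]oxy}(tert-butyl)dimethylsilane | C=C[C@H](CB1OC(C)(C)C(C)(C)O1)CC/C(CO[Si](C)(C)C(C)(C)C)=C/Br | intermediate
15 | (2E,4R,7Z)-8-bromo-7-{[(tert-butyldimethylsilyl)oxy]methyl}-2-methyl-4-[(Bpin)methyl]octa-2,7-dienal | O=C/C(C)=C/[C@H](CB1OC(C)(C)C(C)(C)O1)CC/C(CO[Si](C)(C)C(C)(C)C)=C/Br | intermediate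
16 | tert-butyl{[(2Z,5R,6E)-2-(bromomethylidene)-7-methyl-5-[(Bpin)methyl]nona-6,8-dien-1-yl]oxy}dimethylsilane | C=C/C(C)=C/[C@H](CB1OC(C)(C)C(C)(C)O1)CC/C(CO[Si](C)(C)C(C)(C)C)=C/Br | intermediate
17 | (2Z,5R,6E)-2-(bromomethylidene)-7-methyl-5-[(Bpin)methyl]nona-6,8-dien-1-ol | C=C/C(C)=C/[C@H](CB1OC(C)(C)C(C)(C)O1)CC/C(CO)=C/Br | intermediate
18 | (2Z,5R,6E)-2-(bromomethylidene)-7-methyl-5-[(Bpin)methyl]nona-6,8-dienal | C=C/C(C)=C/[C@H](CB1OC(C)(C)C(C)(C)O1)CC/C(C=O)=C/Br | intermediate
19 | (1R,3aS,4S,7aR)-4-bromo-7-methyl-1-[(Bpin)methyl]-2,3,3a,4,5,7a-hexahydro-1H-indene-3a-carbaldehyde | CC1(C)OB(C[C@@H]2CC[C@]3(C=O)[C@@H](Br)CC=C(C)[C@@H]23)OC1(C)C | intermediate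
20 | (1R,3aS,4S,7aR)-4-bromo-7-methyl-1-[(Bpin)methyl]-2,3,3a,4,5,7a-hexahydro-1H-indene-3a-carboxylic acid | CC1(C)OB(C[C@@H]2CC[C@]3(C(=O)O)[C@@H](Br)CC=C(C)[C@@H]23)OC1(C)C | intermediate
21 | (1R,3aS,4S,7R,7aS)-4-bromo-7-hydroxy-7-methyl-1-[(Bpin)methyl]octahydro-1H-indene-3a-carboxylic acid γ-lactone | CC1(C)OB(C[C@@H]2CC[C@]34C(=O)O[C@](C)(CC[C@@H]3Br)[C@@H]24)OC1(C)C | intermediate
22 | {4-[(2S)-3,3-dimethyloxiran-2-yl]but-1-en-2-yl}lithium | [Li]C(=C)CC[C@@H]1OC1(C)C | intermediate
23 | lithium alkenyl(alkyl)pinacolatoborate formed from 22 and 21 | [Li+].CC1(C)O[B-](C(=C)CC[C@@H]5OC5(C)C)(C[C@@H]2CC[C@]34C(=O)O[C@](C)(CC[C@@H]3Br)[C@@H]24)OC1(C)C | intermediate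
24 | (1S,3aS,4S,7R,7aS)-4-bromo-7-hydroxy-1-{[(1R,4S)-4-hydroxy-3,3-dimethyl-1-(Bpin)cyclohexyl]methyl}-7-methyloctahydro-1H-indene-3a-carboxylic acid γ-lactone | CC1(C)C[C@@](B2OC(C)(C)C(C)(C)O2)(C[C@@H]3CC[C@]45C(=O)O[C@](C)(CC[C@@H]4Br)[C@@H]35)CC[C@@H]1O | intermediate
25 | (1S,3aS,4S,7R,7aS)-4-bromo-1-{[(1R)-3,3-dimethyl-4-oxo-1-(Bpin)cyclohexyl]methyl}-7-hydroxy-7-methyloctahydro-1H-indene-3a-carboxylic acid γ-lactone | CC1(C)C[C@@](B2OC(C)(C)C(C)(C)O2)(C[C@@H]3CC[C@]45C(=O)O[C@](C)(CC[C@@H]4Br)[C@@H]35)CCC1=O | intermediate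
26 | (1S,3aS,4S,7R,7aS)-4-bromo-7-hydroxy-1-{[(1R,4R)-4-hydroxy-3,3-dimethyl-1-(Bpin)cyclohexyl]methyl}-7-methyloctahydro-1H-indene-3a-carboxylic acid γ-lactone | CC1(C)C[C@@](B2OC(C)(C)C(C)(C)O2)(C[C@@H]3CC[C@]45C(=O)O[C@](C)(CC[C@@H]4Br)[C@@H]35)CC[C@H]1O | intermediate
27 | (1S,3aS,4S,7R,7aS)-4-bromo-1-{[(1R,4S)-4-bromo-3,3-dimethyl-1-(Bpin)cyclohexyl]methyl}-7-hydroxy-7-methyloctahydro-1H-indene-3a-carboxylic acid γ-lactone | CC1(C)C[C@@](B2OC(C)(C)C(C)(C)O2)(C[C@@H]3CC[C@]45C(=O)O[C@](C)(CC[C@@H]4Br)[C@@H]35)CC[C@@H]1Br | intermediate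
28 | (1S,3aS,4S,7R,7aS)-4-bromo-1-{[(1S,4S)-4-bromo-1-hydroxy-3,3-dimethylcyclohexyl]methyl}-7-hydroxy-7-methyloctahydro-1H-indene-3a-carboxylic acid γ-lactone | CC1(C)C[C@@](O)(C[C@@H]2CC[C@]34C(=O)O[C@](C)(CC[C@@H]3Br)[C@@H]24)CC[C@@H]1Br | target

**Step count and risks**

Total step count: 20. Longest linear sequence: 17 steps (steps 4–20); the epoxide branch (steps 1–3) joins at step 16.

Steps most likely to fail:

1. Step 16 (proposed new method). The Lewis acid may strip the diol ligand from the boronate complex, the epoxide may open at its secondary carbon or isomerize to a ketone before the C–C bond forms, or the vinyllithium may add to the lactone. The fallback uses known chemistry, sets out from 21 and comes back at 28. Oxidative deborylation (NaBO3, THF/H2O) would give the primary alcohol F1, and Appel iodination (I2, PPh3, imidazole) the primary iodide F2. A samarium Barbier reaction (SmI2, cat. NiI2, THF) of F2 with the known 2,2-dimethylcyclohexane-1,4-dione, which reacts at its unhindered carbonyl, would give the hydroxy ketone F3. This addition has no control over the carbinol centre, so the C1′ epimers would have to be separated. L-Selectride reduction as in step 18 would give the trans-diol F4, and bromination with CBr4/P(n-Oct)3 as in step 19 would give 28.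

2. Step 13. The cis- and trans-fused transition states may not be discriminated well enough under purely thermal conditions. The fallback sets out from 18 and comes back at 20. Pinnick oxidation of 18 would give the trienoic acid F5, and alkylation with allyl bromide/K2CO3 the allyl trienoate F6. Its cycloaddition would be run as a Lewis-acid-complexed ester (Me2AlCl, CH2Cl2, −40 °C), where carbonyl complexation should enforce the carbonyl-endo transition state, to give the cycloadduct allyl ester F7. Pd(PPh3)4/morpholine deallylation would return 20.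

3. Step 19. E2 elimination toward C5′ or failure of substitution at the neopentyl carbon may prevail. The fallback sets out from 26 and comes back at 27. The axial alcohol would be converted (Tf2O, pyridine, −40 °C) into the isolated secondary triflate F8, which is then displaced in a separate SN2 step by LiBr in acetone, again with inversion, to give 27.

**Further compounds**

F1 | step 16 | (1R,3aS,4S,7R,7aS)-4-bromo-7-hydroxy-1-(hydroxymethyl)-7-methyloctahydro-1H-indene-3a-carboxylic acid γ-lactone | OC[C@@H]1CC[C@]23C(=O)O[C@](C)(CC[C@@H]2Br)[C@@H]13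
F2 | step 16 | (1R,3aS,4S,7R,7aS)-4-bromo-7-hydroxy-1-(iodomethyl)-7-methyloctahydro-1H-indene-3a-carboxylic acid γ-lactone | IC[C@@H]1CC[C@]23C(=O)O[C@](C)(CC[C@@H]2Br)[C@@H]13
F3 | step 16 | (1S,3aS,4S,7R,7aS)-4-bromo-7-hydroxy-1-{[(1S)-1-hydroxy-3,3-dimethyl-4-oxocyclohexyl]methyl}-7-methyloctahydro-1H-indene-3a-carboxylic acid γ-lactone | CC1(C)C[C@@](O)(C[C@@H]2CC[C@]34C(=O)O[C@](C)(CC[C@@H]3Br)[C@@H]24)CCC1=O
F4 | step 16 | (1S,3aS,4S,7R,7aS)-4-bromo-1-{[(1S,4R)-1,4-dihydroxy-3,3-dimethylcyclohexyl]methyl}-7-hydroxy-7-methyloctahydro-1H-indene-3a-carboxylic acid γ-lactone | CC1(C)C[C@@](O)(C[C@@H]2CC[C@]34C(=O)O[C@](C)(CC[C@@H]3Br)[C@@H]24)CC[C@H]1O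
F5 | step 13 | (2Z,5R,6E)-2-(bromomethylidene)-7-methyl-5-[(Bpin)methyl]nona-6,8-dienoic acid | C=C/C(C)=C/[C@H](CB1OC(C)(C)C(C)(C)O1)CC/C(C(=O)O)=C/Br
F6 | step 13 | prop-2-en-1-yl (2Z,5R,6E)-2-(bromomethylidene)-7-methyl-5-[(Bpin)methyl]nona-6,8-dienoate | C=C/C(C)=C/[C@H](CB1OC(C)(C)C(C)(C)O1)CC/C(C(=O)OCC=C)=C/Br
F7 | step 13 | prop-2-en-1-yl (1R,3aS,4S,7aR)-4-bromo-7-methyl-1-[(Bpin)methyl]-2,3,3a,4,5,7a-hexahydro-1H-indene-3a-carboxylate | CC1(C)OB(C[C@@H]2CC[C@]3(C(=O)OCC=C)[C@@H](Br)CC=C(C)[C@@H]23)OC1(C)C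
F8 | step 19 | (1S,3aS,4S,7R,7aS)-4-bromo-1-{[(1R,4R)-3,3-dimethyl-1-(Bpin)-4-(trifluoromethanesulfonyloxy)cyclohexyl]methyl}-7-hydroxy-7-methyloctahydro-1H-indene-3a-carboxylic acid γ-lactone | CC1(C)C[C@@](B2OC(C)(C)C(C)(C)O2)(C[C@@H]3CC[C@]45C(=O)O[C@](C)(CC[C@@H]4Br)[C@@H]35)CC[C@H]1OS(=O)(=O)C(F)(F)F
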